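**Retrosynthetic overview**
- Artelasticin ⇒ tetra-O-allyl flavone (deallylation last) ⇒ o-hydroxyaryl 1,3-diketone (ring C by cyclodehydration, O1–C2) ⇒ aryl ester (Baker–Venkataraman transfer, C2–C3 bond) of a 2-hydroxyaryl ketone and 2,4-bis(allyloxy)benzoic acid (ring B, from 2,4-dihydroxybenzoic acid).
- The ketone is a 3,5-diprenyl acylphloroglucinol ⇒ Claisen folding (C4a–C5 bond, ring A) of an open-chain methyl 2,4-diprenyl-3,5,7-trioxo ester.
- Chain ⇒ trianion acylation of methyl 2,4-diprenyl-3,5-dioxohexanoate with the Weinreb amide of 5-methylhex-4-enoic acid (Johnson–Claisen) ⇒ dianion acetylation of α,γ-diprenylated methyl acetoacetate ⇒ methyl acetoacetate and prenyl bromide.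
- Feature: ring A (C4a, C5, C6, C7, C8, C8a) with the C4 carbonyl is an acylphloroglucinol. Its prenyl-bearing C6 and C8 are the C2 and C4 methine carbons of the unfolded tetraketide, and C3 with its prenyl group is the α-carbon of the acyl chain, so all three prenyl groups are placed on enolate carbons before any ring exists.
- Ring order: ring A (step 6), then ring C (step 12); ring B is carried in intact.

Key step: step 6

Remark: the prenyl-bearing sp3 carbons of 4, 6, 12, 13, 21 and 22 are epimerisable stereocentres, and the β-dicarbonyl units are keto–enol mixtures. They are handled as mixtures because all become sp2 before the achiral target. Commercial solutions of LiN(i-Pr)2, LiN(SiMe3)2 and Mg(OMe)2 are assumed.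

**Step 1**
Reactants: 1 methyl acetoacetate; 2 prenyl bromide (1-bromo-3-methylbut-2-ene, two equivalents)
Product: 4 methyl 7-methyl-2-(3-methylbut-2-enyl)-3-oxooct-6-enoate, via keto ester 3 (not isolated)
Conditions: NaH (1.1 equiv), THF, 0 °C; n-BuLi (1.05 equiv), 0 °C; 2 (1.0 equiv), 0 °C; then 2 (1.1 equiv), DMPU, rt to 40 °C; aq NH4Cl
Reagents that add atoms: none
Why: Weiler dianion alkylation, in which the γ-carbanion takes the first prenyl bromide by SN2 and the remaining β-keto ester enolate (of 3) is then alkylated at C2 by the second equivalent; the C2 stereocentre forms racemic and is erased in step 6.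

**Step 2**
Reactants: 4 methyl 7-methyl-2-(3-methylbut-2-enyl)-3-oxooct-6-enoate; 5 N-methoxy-N-methylacetamide
Product: 6 methyl 2,4-bis(3-methylbut-2-enyl)-3,5-dioxohexanoate
Conditions: LiN(i-Pr)2 (2.2 equiv), THF, −78 to 0 °C; 5 (1.1 equiv), −78 to 0 °C; aq NH4Cl
Reagents that add atoms: none
Why: γ-Acylation of a β-keto ester dianion by a Weinreb amide, whose chelated tetrahedral adduct keeps the new diketone away from the base until work-up; the C4 stereocentre is uncontrolled and is erased in step 6.

**Step 3**
Reactants: 7 2-methylbut-3-en-2-ol; 8 triethyl orthoacetate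
Product: 10 ethyl 5-methylhex-4-enoate, via ketene acetal 9 (not isolated)
Conditions: EtCO2H (cat.), neat 8 (excess), 140 °C, EtOH distilled off
Reagents that add atoms: none
Why: Johnson–Claisen rearrangement, in which acid-catalysed exchange gives ketene acetal 9 and its chair-like [3,3] shift forms the C–C bond at the alkene terminus and leaves the trisubstituted alkene; no stereocentre is formed.

**Step 4**
Reactants: 10 ethyl 5-methylhex-4-enoate
Product: 11 N-methoxy-N,5-dimethylhex-4-enamide
Conditions: MeNH(OMe)·HCl (1.5 equiv), i-PrMgCl (3.0 equiv), THF, −20 to 0 °C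
Reagents that add atoms: N,O-dimethylhydroxylamine hydrochloride, CNOC.Cl
Why: Direct ester aminolysis to the Weinreb amide by the chloromagnesium amide made in the flask from the hydrochloride and i-PrMgCl; the isolated alkene is inert.

**Step 5**
Reactants: 6 methyl 2,4-bis(3-methylbut-2-enyl)-3,5-dioxohexanoate; 11 N-methoxy-N,5-dimethylhex-4-enamide
Product: 12 methyl 11-methyl-2,4-bis(3-methylbut-2-enyl)-3,5,7-trioxododec-10-enoate
Conditions: LiN(i-Pr)2 (3.3 equiv), THF, −78 to 0 °C; 11 (1.0 equiv), −78 to −20 °C; cold aq NH4Cl; taken on without chromatography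
Reagents that add atoms: none
Why: Polyanion acylation of a 3,5-dioxo ester, in which the last-formed terminal C6 carbanion of the trianion is the most nucleophilic site and adds to the Weinreb amide, whose stable adduct prevents proton exchange and over-addition; no stereocentre is set.

**Step 6**
Reactants: 12 methyl 11-methyl-2,4-bis(3-methylbut-2-enyl)-3,5,7-trioxododec-10-enoate
Product: 14 1-[2,4,6-trihydroxy-3,5-bis(3-methylbut-2-enyl)phenyl]-5-methylhex-4-en-1-one, via cyclohexanetrione 13 (not isolated)
Conditions: Mg(OMe)2 (5 equiv), degassed MeOH, rt to 65 °C, Ar; cold 1 M HCl to pH 3–4, brief contact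
Reagents that add atoms: none
Why: Mg(OMe)2 turns the C5–C7 β-diketone of 12 into a magnesium-chelated enolate whose central carbon C6, the only unsubstituted doubly activated methylene, adds to the C1 ester carbonyl; loss of methoxide gives trione 13, which enolises to the aromatic triol 14. The closest known reaction type is the magnesium methoxide-promoted Claisen (Dieckmann-type) cyclisation of 3,5,7-triketo esters to acylphloroglucinols, applied here to a 2,4-dialkylated chain. Ring A closes in a 6-exo-trig mode through the C6–C1 bond of the chain, the future C4a–C5 bond of the flavone. No stereocentre is set, because C2 and C4 each keep one hydrogen and become sp2 on aromatisation. The step needs C-acylation at C6 rather than aldol closure or O-acylation: attack of C2 on C7 would make C2 quaternary and cannot aromatise, C8 is the least acidic α-carbon and would have to reach the C3 ketone between two branched carbons, and the pyrone from attack of the C5 enol oxygen on C1 should be reopened by methoxide. Magnesium chelation keeps the C5–C7 unit a carbon nucleophile, and only the Claisen path ends in an aromatic, fully deprotonated product, so the equilibria should drain toward 14.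

**Step 7**
Reactants: 14 1-[2,4,6-trihydroxy-3,5-bis(3-methylbut-2-enyl)phenyl]-5-methylhex-4-en-1-one
Product: 15 1-[2-hydroxy-3,5-bis(3-methylbut-2-enyl)-4,6-bis(prop-2-enoxy)phenyl]-5-methylhex-4-en-1-one
Conditions: allyl bromide (2.3 equiv), K2CO3 (2.5 equiv), acetone, rt to 45 °C, Ar
Reagents that add atoms: allyl bromide, C=CCBr
Why: Williamson etherification in which the para hydroxyl and one of the two equivalent ortho hydroxyls react while the last ortho hydroxyl, hydrogen-bonded to the ketone, stays free, as is usual for 2,4,6-trihydroxyaryl ketones with K2CO3 in an aprotic medium.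

**Step 8**
Reactants: 16 2,4-dihydroxybenzoic acid
Product: 17 prop-2-enyl 2,4-bis(prop-2-enoxy)benzoate
Conditions: allyl bromide (3.5 equiv), K2CO3 (4 equiv), DMF, 60 °C
Reagents that add atoms: allyl bromide, C=CCBr
Why: Threefold SN2 alkylation (Williamson ether synthesis and carboxylate alkylation) of the carboxylate and both phenoxides by a reactive allylic bromide.

**Step 9**
Reactants: 17 prop-2-enyl 2,4-bis(prop-2-enoxy)benzoate
Product: 18 2,4-bis(prop-2-enoxy)benzoic acid
Conditions: NaOH (3 equiv), MeOH–THF–H2O, 50 °C; then 1 M HCl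
Reagents that add atoms: sodium hydroxide, [Na+].[OH-]
Why: Saponification of the allyl ester, to which the aryl allyl ethers are inert.

**Step 10**
Reactants: 15 1-[2-hydroxy-3,5-bis(3-methylbut-2-enyl)-4,6-bis(prop-2-enoxy)phenyl]-5-methylhex-4-en-1-one; 18 2,4-bis(prop-2-enoxy)benzoic acid
Product: 20 2-(5-methylhex-4-enoyl)-4,6-bis(3-methylbut-2-enyl)-3,5-bis(prop-2-enoxy)phenyl 2,4-bis(prop-2-enoxy)benzoate, via acid chloride 19 (not isolated)
Conditions: 18, (COCl)2 (1.3 equiv), DMF (cat.), CH2Cl2, 0 °C to rt, evaporate; 15, NaH (1.2 equiv), THF, 0 °C, then 19, rt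
Reagents that add atoms: none
Why: Acid chloride formation under Vilsmeier catalysis followed by O-acylation of the sodium phenoxide of 15 (nucleophilic acyl substitution); the phenol is far more acidic than the ketone α-hydrogens, so one equivalent of NaH directs the acyl group to oxygen.

**Step 11**
Reactants: 20 2-(5-methylhex-4-enoyl)-4,6-bis(3-methylbut-2-enyl)-3,5-bis(prop-2-enoxy)phenyl 2,4-bis(prop-2-enoxy)benzoate
Product: 21 1-[2,4-bis(prop-2-enoxy)phenyl]-3-[2-hydroxy-3,5-bis(3-methylbut-2-enyl)-4,6-bis(prop-2-enoxy)phenyl]-2-(3-methylbut-2-enyl)propane-1,3-dione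
Conditions: LiN(SiMe3)2 (3.0 equiv), THF, −20 °C to rt; aq NH4Cl
Reagents that add atoms: none
Why: Baker–Venkataraman rearrangement, in which the ketone enolate attacks the neighbouring aryl ester through a six-membered transition state and formation of the phenoxide and diketone enolate makes the transfer irreversible; the new stereocentre between the carbonyls forms racemic and is erased in step 12.

**Step 12**
Reactants: 21 1-[2,4-bis(prop-2-enoxy)phenyl]-3-[2-hydroxy-3,5-bis(3-methylbut-2-enyl)-4,6-bis(prop-2-enoxy)phenyl]-2-(3-methylbut-2-enyl)propane-1,3-dione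
Product: 23 2-[2,4-bis(prop-2-enoxy)phenyl]-3,6,8-tris(3-methylbut-2-enyl)-5,7-bis(prop-2-enoxy)chromen-4-one, via hemiketal 22 (not isolated)
Conditions: NaOAc (3 equiv), AcOH, 100 °C
Reagents that add atoms: none
Why: Cyclodehydration of an o-hydroxyaryl 1,3-diketone, in which the phenol adds to the aryl ketone to give hemiketal 22 and loss of water gives the chromone; the acetate buffer keeps the medium too weakly acidic to cyclise prenyl groups or cleave allyl ethers.

**Step 13**
Reactants: 23 2-[2,4-bis(prop-2-enoxy)phenyl]-3,6,8-tris(3-methylbut-2-enyl)-5,7-bis(prop-2-enoxy)chromen-4-one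
Product: 24 artelasticin, 2-(2,4-dihydroxyphenyl)-5,7-dihydroxy-3,6,8-tris(3-methylbut-2-enyl)chromen-4-one
Conditions: Pd(PPh3)4 (10 mol %), morpholine (20 equiv), THF, rt, Ar, dark
Reagents that add atoms: none
Why: Tsuji–Trost-type deallylation, in which zerovalent palladium ionises the four aryl allyl ethers to π-allyl complexes that morpholine intercepts; the prenyl groups carry no leaving group, and the neutral medium spares the acid-sensitive 2'-hydroxyl/3-prenyl pair.

**Compound list**
1 | methyl acetoacetate | COC(=O)CC(C)=O | starting material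
2 | prenyl bromide (1-bromo-3-methylbut-2-ene) | CC(C)=CCBr | starting material
3 | methyl 7-methyl-3-oxooct-6-enoate (formed as its enolate, not isolated) | COC(=O)CC(=O)CCC=C(C)C | intermediate
4 | methyl 7-methyl-2-(3-methylbut-2-enyl)-3-oxooct-6-enoate (racemic) | COC(=O)C(CC=C(C)C)C(=O)CCC=C(C)C | intermediate
5 | N-methoxy-N-methylacetamide | CON(C)C(C)=O | starting material
6 | methyl 2,4-bis(3-methylbut-2-enyl)-3,5-dioxohexanoate (stereoisomer mixture) | COC(=O)C(CC=C(C)C)C(=O)C(CC=C(C)C)C(C)=O | intermediate
7 | 2-methylbut-3-en-2-ol | CC(C)(O)C=C | starting material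
8 | triethyl orthoacetate | CCOC(C)(OCC)OCC | starting material
9 | 3-(1-ethoxyethenoxy)-3-methylbut-1-ene (ketene acetal, not isolated) | C=C(OCC)OC(C)(C)C=C | intermediate
10 | ethyl 5-methylhex-4-enoate | CCOC(=O)CCC=C(C)C | intermediate
11 | N-methoxy-N,5-dimethylhex-4-enamide | CON(C)C(=O)CCC=C(C)C | intermediate
12 | methyl 11-methyl-2,4-bis(3-methylbut-2-enyl)-3,5,7-trioxododec-10-enoate (stereoisomer mixture) | COC(=O)C(CC=C(C)C)C(=O)C(CC=C(C)C)C(=O)CC(=O)CCC=C(C)C | intermediate
13 | 2-(5-methylhex-4-enoyl)-4,6-bis(3-methylbut-2-enyl)cyclohexane-1,3,5-trione (not isolated) | CC(C)=CCCC(=O)C1C(=O)C(CC=C(C)C)C(=O)C(CC=C(C)C)C1=O | intermediate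
14 | 1-[2,4,6-trihydroxy-3,5-bis(3-methylbut-2-enyl)phenyl]-5-methylhex-4-en-1-one | CC(C)=CCCC(=O)c1c(O)c(CC=C(C)C)c(O)c(CC=C(C)C)c1O | intermediate
15 | 1-[2-hydroxy-3,5-bis(3-methylbut-2-enyl)-4,6-bis(prop-2-enoxy)phenyl]-5-methylhex-4-en-1-one | CC(C)=CCCC(=O)c1c(O)c(CC=C(C)C)c(OCC=C)c(CC=C(C)C)c1OCC=C | intermediate
16 | 2,4-dihydroxybenzoic acid | O=C(O)c1ccc(O)cc1O | starting material
17 | prop-2-enyl 2,4-bis(prop-2-enoxy)benzoate | C=CCOC(=O)c1ccc(OCC=C)cc1OCC=C | intermediate
18 | 2,4-bis(prop-2-enoxy)benzoic acid | O=C(O)c1ccc(OCC=C)cc1OCC=C | intermediate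
19 | 2,4-bis(prop-2-enoxy)benzoyl chloride (not isolated) | O=C(Cl)c1ccc(OCC=C)cc1OCC=C | intermediate
20 | 2-(5-methylhex-4-enoyl)-4,6-bis(3-methylbut-2-enyl)-3,5-bis(prop-2-enoxy)phenyl 2,4-bis(prop-2-enoxy)benzoate | CC(C)=CCCC(=O)c1c(OC(=O)c2ccc(OCC=C)cc2OCC=C)c(CC=C(C)C)c(OCC=C)c(CC=C(C)C)c1OCC=C | intermediate
21 | 1-[2,4-bis(prop-2-enoxy)phenyl]-3-[2-hydroxy-3,5-bis(3-methylbut-2-enyl)-4,6-bis(prop-2-enoxy)phenyl]-2-(3-methylbut-2-enyl)propane-1,3-dione (racemic) | C=CCOc1ccc(C(=O)C(CC=C(C)C)C(=O)c2c(O)c(CC=C(C)C)c(OCC=C)c(CC=C(C)C)c2OCC=C)c(OCC=C)c1 | intermediate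
22 | 2-[2,4-bis(prop-2-enoxy)phenyl]-2-hydroxy-3,6,8-tris(3-methylbut-2-enyl)-5,7-bis(prop-2-enoxy)chroman-4-one (stereoisomer mixture, not isolated) | C=CCOc1ccc(C2(O)Oc3c(CC=C(C)C)c(OCC=C)c(CC=C(C)C)c(OCC=C)c3C(=O)C2CC=C(C)C)c(OCC=C)c1 | intermediate
23 | 2-[2,4-bis(prop-2-enoxy)phenyl]-3,6,8-tris(3-methylbut-2-enyl)-5,7-bis(prop-2-enoxy)chromen-4-one | C=CCOc1ccc(-c2oc3c(CC=C(C)C)c(OCC=C)c(CC=C(C)C)c(OCC=C)c3c(=O)c2CC=C(C)C)c(OCC=C)c1 | intermediate
24 | artelasticin | CC(C)=CCc1c(O)c(CC=C(C)C)c2oc(-c3ccc(O)cc3O)c(CC=C(C)C)c(=O)c2c1O | target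

**Step count**
Total: 13 steps. Longest linear sequence: 9 steps (1, 2, 5, 6, 7, 10, 11, 12, 13).

**Steps most likely to fail**

Step 6. The chain may partition away from the Claisen mode: lactonisation through the C5 enol oxygen to a pyrone that is not reopened, aldol closure from C8 onto the C3 ketone, or retro-Claisen cleavage by methoxide at the doubly branched C3 ketone. Air oxidation of the electron-rich product under base is a further loss. The fallback gives up chain folding for nuclear prenylation; it sets out from Weinreb amide 11 and prenyl bromide 2 and returns at 14. Commercial benzene-1,3,5-triol is converted with chloromethyl methyl ether and NaH in DMF into 1,3,5-tris(methoxymethoxy)benzene F1. Lithiation of F1 between two acetal oxygens (n-BuLi, THF, 0 °C) and addition to 11 should give 5-methyl-1-[2,4,6-tris(methoxymethoxy)phenyl]hex-4-en-1-one F2. Mild methanolysis (HCl in MeOH, 40 °C) should free 5-methyl-1-(2,4,6-trihydroxyphenyl)hex-4-en-1-one F3. Twofold C-prenylation of F3 with 2 in cold aqueous KOH, the classical route to 3,5-diprenyl acylphloroglucinols, then leads to 14.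

Step 5. The third deprotonation may stay incomplete, the amide may be enolised by proton transfer instead of acylating, or the sensitive triketo ester may cyclise during work-up. The fallback brings the C5–C7 unit in as a preformed, ketal-masked acetoacetyl donor so that only a dianion is needed; it sets out from keto ester 3 (isolated when step 1 is stopped after the first equivalent of 2) and from 4, and returns at 12. Ketalisation of 3 (ethylene glycol, pyridinium p-toluenesulfonate, benzene, water removal) should give methyl 2-[2-(4-methylpent-3-enyl)-1,3-dioxolan-2-yl]acetate F4. Aminolysis as in step 4 gives N-methoxy-N-methyl-2-[2-(4-methylpent-3-enyl)-1,3-dioxolan-2-yl]acetamide F5. The dianion of 4 (LiN(i-Pr)2, 2.2 equiv) is acylated with F5 to methyl 2,4-bis(3-methylbut-2-enyl)-6-[2-(4-methylpent-3-enyl)-1,3-dioxolan-2-yl]-3,5-dioxohexanoate F6. Mild hydrolysis (pyridinium p-toluenesulfonate, wet acetone, 40 °C) then unmasks 12.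

Step 11. The acyl transfer may stall because the fully substituted ring twists the ketone and the α-branched enolate reaches the hindered ester slowly, while base-induced cleavage of the ester back to 15 competes. The fallback avoids ester 20 and its rearrangement; it sets out from 15 and acid chloride 19 and returns at 21. The dilithium phenoxide–enolate of 15 (LiN(SiMe3)2, 3.2 equiv, THF, −78 °C) is acylated directly at carbon with 19 on warming to rt; any O-acylated material formed alongside is 20 and is not lost.

**Further compounds**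
F1 | step 6 | 1,3,5-tris(methoxymethoxy)benzene | COCOc1cc(OCOC)cc(OCOC)c1
F2 | step 6 | 5-methyl-1-[2,4,6-tris(methoxymethoxy)phenyl]hex-4-en-1-one | CC(C)=CCCC(=O)c1c(OCOC)cc(OCOC)cc1OCOC
F3 | step 6 | 5-methyl-1-(2,4,6-trihydroxyphenyl)hex-4-en-1-one | CC(C)=CCCC(=O)c1c(O)cc(O)cc1O
F4 | step 5 | methyl 2-[2-(4-methylpent-3-enyl)-1,3-dioxolan-2-yl]acetate | COC(=O)CC1(CCC=C(C)C)OCCO1
F5 | step 5 | N-methoxy-N-methyl-2-[2-(4-methylpent-3-enyl)-1,3-dioxolan-2-yl]acetamide | CON(C)C(=O)CC1(CCC=C(C)C)OCCO1
F6 | step 5 | methyl 2,4-bis(3-methylbut-2-enyl)-6-[2-(4-methylpent-3-enyl)-1,3-dioxolan-2-yl]-3,5-dioxohexanoate | COC(=O)C(CC=C(C)C)C(=O)C(CC=C(C)C)C(=O)CC1(CCC=C(C)C)OCCO1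
F0 | step 11 | none | none
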